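**Plan**
Cuts: (i) the O–tBu mask of the ring-B carboxyl; (ii) in ring A the C1–C6 and C2–C3 bonds; (iii) the depside C(=O)–O(C4′) bond; (iv) on ring B the C4′–O bond and the benzylic CH2–CH2 bond of the heptyl chain.
Enabling feature: ring A is a 2-heptyl-6-hydroxy-4-methoxybenzoate. C1 (acyl-bearing) and C2 (heptyl-bearing) are the two sp carbons of a dec-2-ynoate. C3–C6 are a butadiene oxygenated at C4 (methyl enol ether) and C6 (methyl silyl ketene acetal), so OMe and OH differ from the outset.
Forward: ring B is bought as 2-methoxy-6-methylbenzoic acid and dressed by lateral hexylation, tert-butyl esterification and sterically directed C4′–H borylation/oxidation, then O-acylated with dec-2-ynoic acid.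
Ring A is the only ring built. It is closed last, directly on the depside ester, by [4+2] cycloaddition and aromatisation; acidolysis of the tert-butyl ester ends the route.
Stereochemistry: none is needed. Only regiochemistry counts, set by sterics in the borylation and by polarity in the cycloaddition.
Key step: step 6

Remark: the target SMILES holds no stereocentre, stereogenic double bond or hindered axis, so the compound is achiral and the one structure drawn is what the route delivers; all four starting materials are taken as catalogue compounds.

Step 1
Reactants: 1 2-methoxy-6-methylbenzoic acid; 2 1-iodohexane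
Product: 4 2-heptyl-6-methoxybenzoic acid, via dilithio dianion 3 (not isolated)
Conditions: LDA (2.2 equiv), THF, −78 → 0 °C; 2 (1.2 equiv), −78 °C → rt; 1 M HCl
Reagents that add atoms: none
Why: Two equivalents of LDA turn 1 into the carboxylate-stabilised benzylic dianion 3 (lateral lithiation of an o-toluic acid), whose much more nucleophilic carbanion centre is alkylated by the primary iodide in an SN2 reaction while the carboxylate stays untouched.

Step 2
Reactants: 4 2-heptyl-6-methoxybenzoic acid
Product: 5 tert-butyl 2-heptyl-6-methoxybenzoate
Conditions: Cl3CC(=NH)OtBu (2 equiv), BF3·OEt2 (cat.), CH2Cl2/cyclohexane, rt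
Reagents that add atoms: tert-butyl 2,2,2-trichloroacetimidate, CC(C)(C)OC(=N)C(Cl)(Cl)Cl
Why: In this trichloroacetimidate esterification the protonated imidate releases a tert-butyl cation that the carboxylate oxygen captures, so the O-alkylation never needs attack at the carbonyl group shielded by two ortho substituents.

Step 3
Reactants: 5 tert-butyl 2-heptyl-6-methoxybenzoate
Product: 7 tert-butyl 2-heptyl-4-hydroxy-6-methoxybenzoate, via aryl pinacol boronate 6 (not isolated)
Conditions: [Ir(OMe)(cod)]2 (1.5 mol %), dtbpy (3 mol %), B2pin2 (1.0 equiv), THF, 80 °C; evaporate; Oxone, acetone/H2O, rt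
Reagents that add atoms: bis(pinacolato)diboron, CC1(C)OB(OC1(C)C)B1OC(C)(C)C(C)(C)O1 (boryl group of 6 only); potassium peroxymonosulfate, the active part of Oxone, [K+].[O-]S(=O)(=O)OO (phenol oxygen of 7)
Why: Iridium-catalysed aromatic C–H borylation is ruled by sterics and in this 1,2,3-trisubstituted arene only C4–H has no ortho substituent, so boron enters para to the ester, and the one-pot ipso-oxidation by peroxymonosulfate (1,2-aryl shift from boron to oxygen) turns 6 into the phenol without touching the tert-butyl ester.

Step 4
Reactants: 7 tert-butyl 2-heptyl-4-hydroxy-6-methoxybenzoate; 8 dec-2-ynoic acid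
Product: 9 tert-butyl 4-(dec-2-ynoyloxy)-2-heptyl-6-methoxybenzoate
Conditions: DCC (1.1 equiv), DMAP (5 mol %), CH2Cl2, −10 °C → rt
Reagents that add atoms: none
Why: In this Steglich esterification the carbodiimide-activated acid is passed by catalytic DMAP to the only nucleophile present, the unhindered C4 phenol, and the low temperature and small DMAP loading hold back conjugate addition to the triple bond.

Step 5
Reactants: 10 methyl (E)-3-methoxybut-2-enoate
Product: 12 (1E)-1,3-dimethoxy-1-(trimethylsilyloxy)buta-1,3-diene, via lithium dienolate 11 (not isolated)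
Conditions: LDA (1.1 equiv), THF, −78 °C; TMSCl (1.2 equiv), −78 °C → rt; pentane, filter, distil
Reagents that add atoms: chlorotrimethylsilane, C[Si](C)(C)Cl
Why: Kinetic γ-deprotonation of the vinylogous carbonate gives the extended enolate 11, which the hard silicon electrophile traps on oxygen (silyl ketene acetal formation) to give the diene, drawn as its (1E) isomer although either geometry leads to the same arene.

Step 6
Reactants: 9 tert-butyl 4-(dec-2-ynoyloxy)-2-heptyl-6-methoxybenzoate; 12 (1E)-1,3-dimethoxy-1-(trimethylsilyloxy)buta-1,3-diene
Product: 15 tert-butyl 2-heptyl-4-[(2-heptyl-6-hydroxy-4-methoxybenzoyl)oxy]-6-methoxybenzoate, via cyclohexadiene ketal cycloadduct 13 (not isolated), via aryl trimethylsilyl ether 14 (not isolated)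
Conditions: 12 (4 equiv, two portions), neat, 125 °C, slow Ar sweep; then 10% aq citric acid, THF, rt
Reagents that add atoms: none
Why: The triply donor-substituted diene 12 has its largest HOMO coefficient at the unsubstituted C4 methylene, and the LUMO of ynoate 9, lowered further by the electron-poor aryloxy group, is largest at the heptyl-bearing β-carbon, so a strongly asynchronous normal-demand Diels–Alder reaction (at the stepwise limit a Mukaiyama–Michael addition followed by ring closure) forms C2–C3 ahead of C1–C6. Ring A thus closes as a six-membered carbocycle in an intermolecular [4+2] mode and appears first as the cyclohexa-1,4-diene 13 with a mixed methyl silyl ketal at C6. A 1,4-elimination of methanol across C6 and C3, driven by aromatisation, gives silyl ether 14, and the citric acid wash cleaves the labile aryl O–Si bond to the hydroxyl that hydrogen-bonds to the depside carbonyl in 15, while the argon sweep carries the methanol away from the aryl ester. The closest known reaction type is the Diels–Alder aromatisation of 1,3-dioxygenated 1-silyloxybutadienes with alk-2-ynoates, which gives 6-alkyl-4-methoxysalicylates. The only selectivity needed is regiochemical; it is secured by this matched polarity and reinforced by sterics, because the CH2 terminus meets the substituted alkyne carbon and the ketal carbon ends next to the ester-bearing carbon. The ketal carbon of 13 is a transient stereocentre that forms as a racemate and is erased on aromatisation, so no stereocontrol is required.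

Step 7
Reactants: 15 tert-butyl 2-heptyl-4-[(2-heptyl-6-hydroxy-4-methoxybenzoyl)oxy]-6-methoxybenzoate
Product: 16 2-heptyl-4-[(2-heptyl-6-hydroxy-4-methoxybenzoyl)oxy]-6-methoxybenzoic acid
Conditions: TFA/CH2Cl2 1:3, Et3SiH (2.5 equiv), 0 °C → rt
Reagents that add atoms: none
Why: Acidolysis of the tert-butyl ester runs by alkyl–oxygen cleavage (AAL1), which leaves the aryl ester link and both methyl ethers alone, and triethylsilane reduces the tert-butyl cation before it can alkylate the electron-rich ring A.

**Compound list**
1 | 2-methoxy-6-methylbenzoic acid | COc1cccc(C)c1C(=O)O | starting material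
2 | 1-iodohexane | CCCCCCI | starting material
3 | dilithio dianion of 1 (lithium 2-(lithiomethyl)-6-methoxybenzoate) | [Li]Cc1cccc(OC)c1C(=O)O[Li] | intermediate
4 | 2-heptyl-6-methoxybenzoic acid | CCCCCCCc1cccc(OC)c1C(=O)O | intermediate
5 | tert-butyl 2-heptyl-6-methoxybenzoate | CCCCCCCc1cccc(OC)c1C(=O)OC(C)(C)C | intermediate
6 | tert-butyl 2-heptyl-6-methoxy-4-(4,4,5,5-tetramethyl-1,3,2-dioxaborolan-2-yl)benzoate | CCCCCCCc1cc(B2OC(C)(C)C(C)(C)O2)cc(OC)c1C(=O)OC(C)(C)C | intermediate
7 | tert-butyl 2-heptyl-4-hydroxy-6-methoxybenzoate | CCCCCCCc1cc(O)cc(OC)c1C(=O)OC(C)(C)C | intermediate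
8 | dec-2-ynoic acid | CCCCCCCC#CC(=O)O | starting material
9 | tert-butyl 4-(dec-2-ynoyloxy)-2-heptyl-6-methoxybenzoate | CCCCCCCC#CC(=O)Oc1cc(CCCCCCC)c(C(=O)OC(C)(C)C)c(OC)c1 | intermediate
10 | methyl (E)-3-methoxybut-2-enoate | CO/C(C)=C/C(=O)OC | starting material
11 | lithium (1Z)-1,3-dimethoxybuta-1,3-dien-1-olate (same spatial arrangement as 12) | C=C(OC)/C=C(\OC)O[Li] | intermediate
12 | (1E)-1,3-dimethoxy-1-(trimethylsilyloxy)buta-1,3-diene | C=C(OC)/C=C(\OC)O[Si](C)(C)C | intermediate
13 | tert-butyl 2-heptyl-4-{[2-heptyl-4,6-dimethoxy-6-(trimethylsilyloxy)cyclohexa-1,4-diene-1-carbonyl]oxy}-6-methoxybenzoate (racemic at the ketal carbon) | CCCCCCCC1=C(C(=O)Oc2cc(CCCCCCC)c(C(=O)OC(C)(C)C)c(OC)c2)C(OC)(O[Si](C)(C)C)C=C(OC)C1 | intermediate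
14 | tert-butyl 2-heptyl-4-{[2-heptyl-4-methoxy-6-(trimethylsilyloxy)benzoyl]oxy}-6-methoxybenzoate | CCCCCCCc1cc(OC)cc(O[Si](C)(C)C)c1C(=O)Oc1cc(CCCCCCC)c(C(=O)OC(C)(C)C)c(OC)c1 | intermediate
15 | tert-butyl 2-heptyl-4-[(2-heptyl-6-hydroxy-4-methoxybenzoyl)oxy]-6-methoxybenzoate | CCCCCCCc1cc(OC)cc(O)c1C(=O)Oc1cc(CCCCCCC)c(C(=O)OC(C)(C)C)c(OC)c1 | intermediate
16 | 2-heptyl-4-[(2-heptyl-6-hydroxy-4-methoxybenzoyl)oxy]-6-methoxybenzoic acid | CCCCCCCc1cc(OC)cc(O)c1C(=O)Oc1cc(CCCCCCC)c(C(=O)O)c(OC)c1 | target

Total step count: 7 (one-pot sequences counted once).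
Longest linear sequence: 6 (steps 1, 2, 3, 4, 6, 7); step 5 is the side branch.

**Steps most likely to fail**

Step 6. Several things could go wrong:
- The cycloaddition at the β-alkylated triple bond may be so slow that thermal decay of the ketene acetal wins.
- The released methanol may cleave the activated aryl ester link.
- The ketal may collapse with loss of silanol in place of methanol.

The fallback moves the cycloaddition to a sturdy alkyl ester and makes the depside bond afterwards. It sets out from 8 and 12. Acid 8 is alkylated with benzyl bromide (K2CO3, DMF, rt) to benzyl dec-2-ynoate F1. This ester tolerates long heating with 12 (neat, 150 °C) and after mild acidic work-up should give benzyl 2-heptyl-6-hydroxy-4-methoxybenzoate F2. Hydrogenolysis (H2, Pd/C, EtOAc) frees 2-heptyl-6-hydroxy-4-methoxybenzoic acid F3. Carbodiimide condensation of F3 with phenol 7 (DCC, toluene, rt) is the classical depside coupling, in which the chelated ortho-hydroxyl needs no protection. It comes back to the route at 15.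

Step 4. DMAP or the phenol may add in conjugate fashion to the activated triple bond, and an O→N acyl shift on the carbodiimide adduct may drain the activated acid. The fallback drops both the carbodiimide and the nucleophilic catalyst and sets out from 8. The acid is converted under neutral conditions with 1-chloro-N,N,2-trimethylprop-1-en-1-amine (CH2Cl2, 0 °C) into dec-2-ynoyl chloride F4. This is added to phenol 7 and iPr2NEt in CH2Cl2 at −20 °C and comes back to the route at 9.

Step 1. The second, benzylic deprotonation of the carboxylate may stay incomplete. Proton exchange between product and dianion may lead to over-alkylation, and residual amide base may eliminate HI from the iodide. The fallback reverses the order of the first two steps, so that an ester and not a carboxylate acidifies the methyl group. It sets out from 1. The trichloroacetimidate esterification gives tert-butyl 2-methoxy-6-methylbenzoate F5, whose bulky, doubly ortho-flanked ester resists self-condensation. Lateral deprotonation with one equivalent of LDA (THF, −78 °C) and alkylation with 2 comes back to the route at 5 and bypasses 4.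

**Further compounds**
F1 | step 6 | benzyl dec-2-ynoate | CCCCCCCC#CC(=O)OCc1ccccc1
F2 | step 6 | benzyl 2-heptyl-6-hydroxy-4-methoxybenzoate | CCCCCCCc1cc(OC)cc(O)c1C(=O)OCc1ccccc1
F3 | step 6 | 2-heptyl-6-hydroxy-4-methoxybenzoic acid | CCCCCCCc1cc(OC)cc(O)c1C(=O)O
F4 | step 4 | dec-2-ynoyl chloride | CCCCCCCC#CC(=O)Cl
F5 | step 1 | tert-butyl 2-methoxy-6-methylbenzoate | COc1cccc(C)c1C(=O)OC(C)(C)C
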